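The runs are calculated on assumed constants, noise included.

Late in the dawn flask, between 120 min and 150 min, X rose by a mere 1.7 percentage points while G still stood at 26.4 %, and I began my reckoning from that tail.

| setting | dawn | midnight | flask |
|---|---|---|---|
| G | 0.10 M | 0.10 M | 0.10 M |
| J | 0.070 M | 0.070 M | 0.0700 M |
| Q | 0.020 M | 0.030 M | 0.0200 M |
| remark | the very flask that is asked about, followed so far | run made earlier |  |
| time |  |  | 4.0 h |
| volume of the second phase over the first |  |  | 0.25 |

| run | time / min | X / % | G / % |
|---|---|---|---|
| dawn | 20.0 | 24.8 | 55.9 |
| dawn | 40.0 | 37.7 | 42.2 |
| dawn | 60.0 | 45.0 | 34.8 |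
| dawn | 80.0 | 48.9 | 31.6 |
| dawn | 90.0 | 49.5 | 30.3 |
| dawn | 120 | 52.1 | 28.5 |
| dawn | 150 | 53.8 | 26.4 |
| midnight | 2.00 | 1.0 | 69.3 |
| midnight | 3.00 | 2.5 | 67.4 |
| midnight | 5.00 | 5.4 | 65.0 |
| midnight | 8.00 | 9.5 | 60.0 |
| midnight | 10.0 | 12.3 | 57.8 |
| midnight | 15.0 | 18.1 | 52.4 |
| midnight | 25.0 | 27.3 | 43.2 |

(scatter of a reading: 0.3 percentage points)

- in the second phase: J; everything else is in the first
- charges count per volume of the first phase; a concentration in a rate is the amount of a species over the volume of its own phase; every rate counts per litre of the first phase
- X taken out counts as made
- the analysis behind the earlier runs scatters by 0.3 percentage points, standard deviation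
- the earlier runs hold the two phases in the same ratio of volumes as the flask asked about
- additions bring no volume worth counting

- eta: change nothing and wait 80 min more
- alpha: at 4.0 h take out 90 % of the X then present, then wait 80 min
- gamma: at 4.0 h add G, 50.0 % of the amount charged, then wait 80 min

* X, in percent of the G first charged, at 4.0 h
* the option that brings most further X ("none" if no option brings more than 2 percentage points) (eta / alpha / gamma / none)
* X present, with what was taken out counted in, in percent of the G first charged, after eta
* X present, with what was taken out counted in, in percent of the G first charged, after alpha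

At the last dawn reading G plus X came to 80.2 %, close to the charge less one G per Q, 80.0 %, so I took Q as having bound its share of G early. The bench rule counts charges: J, at 70.0 % of the G charged, is the limiting reagent, and the rate follows free G times the J not yet turned into X. But from the window 40.0 min to 60.0 min to the window 120 min to 150 min that product falls by a factor 2.36, while the rate as read falls by a factor 6.44, so the rule had stopped working with 16 points of J still uncounted.

I therefore named the tail time τ, the time in which the rate of X falls by a factor e, and read it as the distance between those windows over the logarithm of that factor: 45.6 min. What is still to come then equals the gain of the last window of length w divided by one less than exp(w/τ). The gain from 60.0 min to 120 min leaves 2.6 points to come after 120 min, so the tail ends near 54.7 %. At 4.0 h I expected 54.5 %, and eta should add 0.16 points. I judged the tail a drain on J rather than a reversal, which these readings cannot prove, so I gave alpha the same gain. For gamma I scaled it by the rise in free G, to 0.46 points, below 2 points, and I answered none.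

The forecast differed, giving 55.7 %, 56.2 % after eta, 61.1 % after alpha and the choice gamma, on its ground that the “late stall, with G and J still present, points to reversibility”.

The simulation gave 54.3 %, then 54.4 % after eta and 54.4 % after alpha; eta, alpha and gamma brought 0.15 points, 0.15 points and 0.22 points, and the best option was none.

    Z ⇌ J, rate k1*([Z] - [J]/K1) per volume of the first phase (partition coefficient = 13.0, kL = 0.00310 /s)
    G + Z → X (k = 0.0550 /M/s)
    G + Q → E (k = 4.10 /M/s)
    Z → D (k = 7.50 × 10⁻⁴ /s)

In this flask J fell from 4.31 % to 0.331 % of its charge between 120 min and 4.0 h, a decay time of 46.8 min against τ of 45.6 min. The neighbour flask, the same charges left until 1.0 h, gets the same reckoning: it stopped with X at 44.8 % and J at 17.1 % of its charge, and carrying that J on by τ over the 3.95 tail times up to 4.0 h gives 0.330 %, where the table of the flask at 4.0 h holds 0.331 %.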